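## Retrosynthetic overview
1. The phenol is unmasked last. The (Z)-cinnamate C=C is cut by a Still–Gennari olefination between O-TBS-vanillin and a C19 phosphonoacetate, which is made by acylating the only primary OH of labda-13(16),14-diene-8α,19-diol.
2. The diol goes back to an 8α,17-epoxy 19-methyl ester. One LiAlH4 reduction gives both the 8α-carbinol (C8 set by α-face epoxidation of the 8(17)-methylene) and the C19 carbinol.
3. The 2-substituted butadiene is cut at C13–C14 by Stille vinylation of the kinetic enol triflate of a C13 methyl ketone.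
4. The methyl ketone comes from chemoselective oxidative cleavage of the 13-ene of methyl isocupressate. This normal-series labdane already holds C4, C5, C9, C10 and the axial C19 carboxyl.
5. Ring order: no carbocycle is built. Rings A and B (trans-decalin) come intact from the chiral pool and the arene from vanillin. The only ring formed is the oxirane (step 3), which is opened again in step 6.

Assumption: the labdane acid of step 1 (sold as a phytochemical reference substance) and the phosphonoacetic acid of step 7 (a catalogue reagent) are taken as commercially available.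

Numbering: labdane numbering is used. C17 is on C8, C19 is the axial β carbon on C4, C18 is the equatorial methyl on C4, C20 is on C10, and C16 is on C13.

## Route

Step 1
Reactants: 1 isocupressic acid
Product: 2 methyl isocupressate [methyl (13E)-15-hydroxylabda-8(17),13-dien-19-oate]
Conditions: MeI (1.5 equiv), K2CO3 (1.5 equiv), DMF, rt, 4 h
Reagents that add atoms: iodomethane, CI
Why: Carboxylate SN2 O-alkylation is insensitive to the steric shielding of the axial C19 acid, leaves the allylic alcohol alone under K2CO3, and removes the acidic proton before the enolate chemistry, with no stereocentre touched.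

Step 2
Reactants: 2 methyl isocupressate
Product: 4 methyl 13-oxo-14,15-dinorlabd-8(17)-en-19-oate, via 13,14,15-triol 3 (not isolated)
Conditions: OsO4 (2 mol %), NaIO4 (3.5 equiv), 2,6-lutidine (2 equiv), 1,4-dioxane/H2O 3:1, rt, stopped when 2 is consumed
Reagents that add atoms: osmium tetroxide, O=[Os](=O)(=O)=O; sodium periodate, [Na+].[O-]I(=O)(=O)=O
Why: In this Lemieux–Johnson oxidation OsO4 adds to the open-chain trisubstituted 13-ene faster than to the 8(17)-methylene, which is shielded by the axial C20 methyl and the C9 chain, and NaIO4 cleaves triol 3 to the C13 methyl ketone while C14 and C15 leave as one-carbon fragments.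

Step 3
Reactants: 4 methyl 13-oxo-14,15-dinorlabd-8(17)-en-19-oate
Product: 5 methyl 8α,17-epoxy-13-oxo-14,15-dinorlabdan-19-oate
Conditions: mCPBA (1.2 equiv), CH2Cl2, 0 °C, 2 h; the minor 8β,17-epoxide is removed on silica
Reagents that add atoms: mCPBA, O=C(OO)c1cccc(Cl)c1
Why: In this Prilezhaev epoxidation the only remaining alkene is attacked from the α face because the β face is blocked by the syn-axial C20 methyl, which sets C8 (oxygen α and equatorial, C17 β and axial), and the acyclic methyl ketone is too slow for Baeyer–Villiger oxidation at 0 °C.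

Step 4
Reactants: 5 methyl 8α,17-epoxy-13-oxo-14,15-dinorlabdan-19-oate
Product: 7 methyl 8α,17-epoxy-13-(trifluoromethylsulfonyloxy)-14,15-dinorlabd-13(16)-en-19-oate, via lithium 13(16)-enolate 6 (not isolated)
Conditions: LiN(iPr)2 (LDA, commercial solution, 1.1 equiv), THF, −78 °C, 45 min; then Comins' reagent (1.2 equiv), −78 to −20 °C
Reagents that add atoms: Comins' reagent, N-(5-chloropyridin-2-yl)bis(trifluoromethanesulfonimide), FC(F)(F)S(=O)(=O)N(c1ccc(Cl)cn1)S(=O)(=O)C(F)(F)F
Why: Kinetic deprotonation by the hindered amide takes a C16 methyl proton rather than a C12 proton, and O-sulfonylation of enolate 6 at low temperature freezes this regiochemistry as the 1-alken-2-yl triflate, while the ester has no α-hydrogen and the epoxide is inert at −78 °C.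

Step 5
Reactants: 7 methyl 8α,17-epoxy-13-(trifluoromethylsulfonyloxy)-14,15-dinorlabd-13(16)-en-19-oate
Product: 8 methyl 8α,17-epoxylabda-13(16),14-dien-19-oate
Conditions: Bu3SnCH=CH2 (1.2 equiv), Pd(PPh3)4 (5 mol %), LiCl (3 equiv), THF, 55 °C
Reagents that add atoms: tributyl(vinyl)stannane, C=C[Sn](CCCC)(CCCC)CCCC
Why: In this Stille cross-coupling, oxidative addition of zerovalent palladium into the C13–OTf bond, chloride exchange, vinyl transmetalation and reductive elimination give the 2-substituted 1,3-butadiene regiospecifically, and neither the non-allylic epoxide nor the hindered ester reacts.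

Step 6
Reactants: 8 methyl 8α,17-epoxylabda-13(16),14-dien-19-oate
Product: 9 labda-13(16),14-diene-8α,19-diol
Conditions: LiAlH4 (4 equiv), THF, 0 °C to reflux, 3 h; H2O/aq NaOH work-up
Reagents that add atoms: none
Why: In this hydride reduction LiAlH4 opens the epoxide by SN2 attack at the primary C17, so the C8–O bond and the 8α (8R) configuration are kept and C17 becomes the axial β-methyl, the hindered ester is reduced to the C19 carbinol in the same pot, and the unactivated diene is inert.

Step 7
Reactants: 9 labda-13(16),14-diene-8α,19-diol; 10 2-[bis(2,2,2-trifluoroethoxy)phosphoryl]acetic acid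
Product: 12 8α-hydroxylabda-13(16),14-dien-19-yl 2-[bis(2,2,2-trifluoroethoxy)phosphoryl]acetate, via O-acylisourea 11 (not isolated)
Conditions: DCC (1.5 equiv), DMAP (0.1 equiv), 10 (1.5 equiv), CH2Cl2, 0 °C to rt
Reagents that add atoms: none
Why: In this Steglich esterification only the primary C19 hydroxyl is acylated by the activated acid 11, the tertiary C8 hydroxyl being inert, so no protecting group is needed on the terpene.

Step 8
Reactants: 13 vanillin
Product: 14 4-(tert-butyldimethylsilyloxy)-3-methoxybenzaldehyde (O-TBS-vanillin)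
Conditions: TBSCl (1.1 equiv), imidazole (1.5 equiv), DMF, rt, 2 h
Reagents that add atoms: tert-butyldimethylsilyl chloride, CC(C)(C)[Si](C)(C)Cl
Why: Silyl ether protection removes the acidic phenol proton, which would otherwise quench the phosphonate anion and deactivate the aldehyde as its phenoxide.

Step 9
Reactants: 12 8α-hydroxylabda-13(16),14-dien-19-yl 2-[bis(2,2,2-trifluoroethoxy)phosphoryl]acetate; 14 O-TBS-vanillin
Product: 16 8α-hydroxylabda-13(16),14-dien-19-yl (Z)-3-[4-(tert-butyldimethylsilyloxy)-3-methoxyphenyl]prop-2-enoate, via potassium phosphonate carbanion 15 (not isolated)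
Conditions: KN(SiMe3)2 (KHMDS, 1.05 equiv), 18-crown-6 (3 equiv), THF, −78 °C, 20 min; then 14 (1.2 equiv), −78 °C, 2 h, light excluded
Reagents that add atoms: none
Why: In the Still–Gennari variant of the Horner–Wadsworth–Emmons olefination the electron-poor trifluoroethyl phosphonate and the dissociated potassium ion make the kinetic adduct collapse irreversibly to the (Z)-cinnamate, and one equivalent of base deprotonates only the far more acidic P–CH2–CO position, not the tertiary alcohol.

Step 10
Reactants: 16 8α-hydroxylabda-13(16),14-dien-19-yl (Z)-3-[4-(tert-butyldimethylsilyloxy)-3-methoxyphenyl]prop-2-enoate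
Product: 17 8α-hydroxylabda-13(16),14-dien-19-yl (Z)-ferulate (CNP0142252.2, the target)
Conditions: TBAF (1.1 equiv), AcOH (1.2 equiv), THF, 0 °C, 20 min, light excluded
Reagents that add atoms: none
Why: Fluoride-induced desilylation of an aryl silyl ether is fast at 0 °C, and the acetic acid buffer suppresses free phenoxide, so the ester, diene, tertiary alcohol and (Z)-alkene stay unchanged.

## Compound list
1 | isocupressic acid, (13E)-15-hydroxylabda-8(17),13-dien-19-oic acid (4S,5R,9S,10R; 5α-H, 9α-H, 10β-CH3, axial 4β-CO2H) | OC/C=C(\C)CC[C@@H]1[C@@]2(C)CCC[C@](C)(C(=O)O)[C@@H]2CCC1=C | starting material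
2 | methyl isocupressate, methyl (13E)-15-hydroxylabda-8(17),13-dien-19-oate | OC/C=C(\C)CC[C@@H]1[C@@]2(C)CCC[C@](C)(C(=O)OC)[C@@H]2CCC1=C | intermediate
3 | 13,14,15-triol, methyl 13,14,15-trihydroxylabd-8(17)-en-19-oate (syn addition, both facial isomers at C13/C14; formed in the flask) | OCC(O)C(C)(O)CC[C@@H]1[C@@]2(C)CCC[C@](C)(C(=O)OC)[C@@H]2CCC1=C | intermediate
4 | methyl 13-oxo-14,15-dinorlabd-8(17)-en-19-oate (4S,5R,9S,10R) | CC(=O)CC[C@@H]1[C@@]2(C)CCC[C@](C)(C(=O)OC)[C@@H]2CCC1=C | intermediate
5 | methyl 8α,17-epoxy-13-oxo-14,15-dinorlabdan-19-oate (4S,5R,8R,9R,10S; epoxide O α, C17 β) | CC(=O)CC[C@@H]1[C@@]2(C)CCC[C@](C)(C(=O)OC)[C@@H]2CC[C@]13CO3 | intermediate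
6 | lithium 13(16)-enolate of 5 (formed in the flask) | [Li+].C=C([O-])CC[C@@H]1[C@@]2(C)CCC[C@](C)(C(=O)OC)[C@@H]2CC[C@]13CO3 | intermediate
7 | methyl 8α,17-epoxy-13-(trifluoromethylsulfonyloxy)-14,15-dinorlabd-13(16)-en-19-oate | C=C(OS(=O)(=O)C(F)(F)F)CC[C@@H]1[C@@]2(C)CCC[C@](C)(C(=O)OC)[C@@H]2CC[C@]13CO3 | intermediate
8 | methyl 8α,17-epoxylabda-13(16),14-dien-19-oate | C=CC(=C)CC[C@@H]1[C@@]2(C)CCC[C@](C)(C(=O)OC)[C@@H]2CC[C@]13CO3 | intermediate
9 | labda-13(16),14-diene-8α,19-diol (4S,5R,8R,9R,10S) | C=CC(=C)CC[C@@H]1[C@@]2(C)CCC[C@](C)(CO)[C@@H]2CC[C@@]1(C)O | intermediate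
10 | 2-[bis(2,2,2-trifluoroethoxy)phosphoryl]acetic acid | OC(=O)CP(=O)(OCC(F)(F)F)OCC(F)(F)F | starting material
11 | O-acylisourea from 10 and DCC (formed in the flask) | O=C(CP(=O)(OCC(F)(F)F)OCC(F)(F)F)OC(NC1CCCCC1)=NC1CCCCC1 | intermediate
12 | 8α-hydroxylabda-13(16),14-dien-19-yl 2-[bis(2,2,2-trifluoroethoxy)phosphoryl]acetate | C=CC(=C)CC[C@@H]1[C@@]2(C)CCC[C@](C)(COC(=O)CP(=O)(OCC(F)(F)F)OCC(F)(F)F)[C@@H]2CC[C@@]1(C)O | intermediate
13 | vanillin, 4-hydroxy-3-methoxybenzaldehyde | COc1cc(C=O)ccc1O | starting material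
14 | O-TBS-vanillin, 4-(tert-butyldimethylsilyloxy)-3-methoxybenzaldehyde | COc1cc(C=O)ccc1O[Si](C)(C)C(C)(C)C | intermediate
15 | potassium phosphonate carbanion of 12 (formed in the flask) | [K+].C=CC(=C)CC[C@@H]1[C@@]2(C)CCC[C@](C)(COC(=O)[CH-]P(=O)(OCC(F)(F)F)OCC(F)(F)F)[C@@H]2CC[C@@]1(C)O | intermediate
16 | 8α-hydroxylabda-13(16),14-dien-19-yl (Z)-3-[4-(tert-butyldimethylsilyloxy)-3-methoxyphenyl]prop-2-enoate | C=CC(=C)CC[C@@H]1[C@@]2(C)CCC[C@](C)(COC(=O)/C=C\c3ccc(O[Si](C)(C)C(C)(C)C)c(OC)c3)[C@@H]2CC[C@@]1(C)O | intermediate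
17 | 8α-hydroxylabda-13(16),14-dien-19-yl (Z)-ferulate, CNP0142252.2 (4S,5R,8R,9R,10S; Z) | C=CC(=C)CC[C@@H]1[C@@]2(C)CCC[C@](C)(COC(=O)/C=C\c3ccc(O)c(OC)c3)[C@@H]2CC[C@@]1(C)O | target

## Step count and risks
Total step count: 10. Longest linear sequence: 9 (steps 1 to 7, then 9 and 10). Step 8 is a one-step side branch.

**Risk 1, step 2.** The cleavage relies on OsO4 distinguishing two alkenes by sterics alone, and over-oxidation would turn the 8(17)-methylene into the 8-ketone.
- The fallback sets out from 2 and comes back at 4.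
- It uses the allylic hydroxyl as a directing group instead.
- VO(acac)2 (2 mol %) and t-BuOOH in CH2Cl2 at 0 °C epoxidise only the 13-ene and give methyl 13,14-epoxy-15-hydroxylabd-8(17)-en-19-oate F1.
- H5IO6 in THF/H2O at 0 °C then hydrolyses the epoxide to triol 3 and cleaves it to 4.
- The isolated 8(17)-methylene responds to neither reagent.

**Risk 2, step 4.** Deprotonation at C12 instead of C16 would end, after step 5, in hard-to-separate communic-type 12,14-dienes, and the spiro-epoxide sits through base and later LiCl.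
- The fallback sets out from 4 and comes back at 8. It avoids regioselective enolisation by discarding C16 and putting both alkene termini back one at a time.
- Haloform degradation (NaOBr from Br2/NaOH, dioxane/H2O, 0 °C) gives 19-methoxy-19-oxo-14,15,16-trinorlabd-8(17)-en-13-oic acid F2.
- EDC·HCl, MeNH(OMe)·HCl and Et3N give the N-methoxy-N-methylamide of that acid F3.
- CH2=CHMgBr (THF, −78 to 0 °C, cold acidic quench) gives methyl 13-oxo-16-norlabda-8(17),14-dien-19-oate F4.
- mCPBA at 0 °C epoxidises only the electron-rich 8(17)-ene, from the α face, and gives methyl 8α,17-epoxy-13-oxo-16-norlabd-14-en-19-oate F5.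
- Wittig methylenation (Ph3P=CH2 from MePPh3Br/KOtBu, THF, 0 °C) then gives 8.

**Risk 3, step 9.** The Z:E ratio and conversion may drop with the electron-rich aldehyde on a bulky ester, and the acid 10 is the least common purchased reagent.
- The fallback sets out from 9 and comes back at 16. It replaces kinetic Z-olefination by E-olefination followed by photochemical E-to-Z isomerisation.
- DCC/DMAP coupling of 9 with commercial diethylphosphonoacetic acid gives 8α-hydroxylabda-13(16),14-dien-19-yl 2-(diethoxyphosphoryl)acetate F6.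
- Masamune–Roush olefination with 14 (LiCl, DBU, MeCN, rt) gives the (E)-isomer of 16 F7.
- Irradiation at 350–365 nm in dilute degassed MeCN excites only the cinnamate chromophore, since the diene absorbs far below 300 nm, and gives a photostationary E/Z mixture of roughly 1:1.
- 16 is separated from this mixture on silica and F7 is recycled.

## Further compounds
F1 | step 2 | methyl 13,14-epoxy-15-hydroxylabd-8(17)-en-19-oate (trans-epoxide, both facial isomers) | OCC3OC3(C)CC[C@@H]1[C@@]2(C)CCC[C@](C)(C(=O)OC)[C@@H]2CCC1=C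
F2 | step 4 | 19-methoxy-19-oxo-14,15,16-trinorlabd-8(17)-en-13-oic acid | OC(=O)CC[C@@H]1[C@@]2(C)CCC[C@](C)(C(=O)OC)[C@@H]2CCC1=C
F3 | step 4 | N-methoxy-N-methylamide of F2 | CON(C)C(=O)CC[C@@H]1[C@@]2(C)CCC[C@](C)(C(=O)OC)[C@@H]2CCC1=C
F4 | step 4 | methyl 13-oxo-16-norlabda-8(17),14-dien-19-oate | C=CC(=O)CC[C@@H]1[C@@]2(C)CCC[C@](C)(C(=O)OC)[C@@H]2CCC1=C
F5 | step 4 | methyl 8α,17-epoxy-13-oxo-16-norlabd-14-en-19-oate | C=CC(=O)CC[C@@H]1[C@@]2(C)CCC[C@](C)(C(=O)OC)[C@@H]2CC[C@]13CO3
F6 | step 9 | 8α-hydroxylabda-13(16),14-dien-19-yl 2-(diethoxyphosphoryl)acetate | C=CC(=C)CC[C@@H]1[C@@]2(C)CCC[C@](C)(COC(=O)CP(=O)(OCC)OCC)[C@@H]2CC[C@@]1(C)O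
F7 | step 9 | 8α-hydroxylabda-13(16),14-dien-19-yl (E)-3-[4-(tert-butyldimethylsilyloxy)-3-methoxyphenyl]prop-2-enoate | C=CC(=C)CC[C@@H]1[C@@]2(C)CCC[C@](C)(COC(=O)/C=C/c3ccc(O[Si](C)(C)C(C)(C)C)c(OC)c3)[C@@H]2CC[C@@]1(C)O
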